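**Remarks on conventions and assumptions**

- Locants C1–C15 are those of the germacrane skeleton of the target and are used for every intermediate: C1 ketone, C2=C3 enol ether, C4=C5 alkene, C6 lactone carbinol, C7, C8 ester carbinol, C9 methylene, C10 quaternary carbon, C11=C13 methylene, C12 lactone carbonyl, C14 methyl, C15 hydroxymethyl.
- Acetoin is used as the racemate, because its stereocentre becomes the planar C10 of a furan. (S)-Glyceraldehyde acetonide is taken as a commercial reagent.
- CIP descriptors at C6 and C7 change along the route only because substituent priorities change. The single configurational change is the inversion at C8 in step 16.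

## Analysis of the target

Target 34 is a germacrane-type sesquiterpene lactone whose ten-membered carbocycle (C1–C10) is bridged by an oxygen between C3 and C10, so that C10, O, C3, C2 and C1 form a furan-3(2H)-one. The carbocycle is fused at C6/C7 to an α-methylene-γ-butyrolactone (O6, C12, C11=C13). Three of the four stereocentres are contiguous, C6 (R), C7 (R) and C8 (R): along the C5–C9 chain drawn as a zigzag, O6 and C11 are syn (a trans-lactone) and C11 and O8 are anti. The fourth, C10 (S), is a quaternary, oxygen-bearing carbon with the C14 methyl group, separated from the others by the C9 methylene. The C4=C5 bond is Z and carries the C15 hydroxymethyl group. Sensitive groups are two Michael acceptors (the α-methylene lactone and the C8 methacrylate), the cross-conjugated dienyl furanone (a vinylogous ester) and the allylic primary alcohol. The difficulty is the strained bicyclic core: a medium ring holding three sp2 centres (C3, C4, C5) has to be closed onto a fully substituted carbon, and C10 has no neighbouring stereocentre to direct it. The strategy rests on one feature: C10 is α to the C1 ketone and bound to the ring oxygen, so in the 3-oxyfuran form it is the nucleophilic 2-position of an aromatic furan, and its neighbour C9 is a methylene next to oxygenated C8, that is, the terminal carbon of a C8–C9 epoxide.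

## Retrosynthetic reasoning

**End game (C15–O, C12 oxidation level, C8 ester).** Target 34 is traced to its p-methoxybenzyl ether 33, and the lactone of 33 to diol 30 by oxidation of C12 and closure onto O6. Diol 30 comes from the bis-silyl ether 29, and 29 from alcohol 28 by acylation of O8. The lactone is carried as a silylated 2-methylene-1,4-diol because an α-methylene lactone would itself be an electrophile for the furan nucleophile of the key step. The methacrylate goes on before O6 is freed, so only O6 can close onto C12. The benzyl-type ether on C15 stays to the end, so the oxidant sees one primary allylic alcohol only.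

**Key disconnection (C9–C10).** In 28 the bond between the quaternary C10 and the C9 methylene is cut. This is the only cut that removes the ring strain and the isolated stereocentre together, and it leaves a precursor, 27, in which both reacting partners are latent in the target's own oxidation pattern: the furanone as its silyl enol ether (an aromatic 3-silyloxyfuran) and the C8 carbinol as a terminal oxirane. The forward reaction has to form a quaternary carbon, close the ring and choose one face of a planar furan.

**C3–C4 bond.** Precursor 27 is cut between the furan and the alkene into vinyl iodide 26 and furyl stannane 6. An sp2–sp2 bond between an electron-rich furan and a Z-iodoalkene is well suited to palladium coupling, and the acid-sensitive silyloxyfuran then enters one step before it is used. Stannane 6 goes back through silyloxyfuran 4 and furanone 3 to acetoin 1 by a one-carbon homologation and cyclodehydration.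

**Oxirane, with inversion at C8.** Epoxide 26 is traced to mesylate 24, in which O9 is the nucleophile and O8 the leaving group, and 24 through 23, 22 and 21 to lactone 20. Closing the oxirane with inversion is deliberate; the reason lies in the next disconnection.

**C6–C7 bond.** Lactone 20 is cut between the two carbinol-flanked carbons into bromobutenolide 18 and iodoenal 11. An allylation of this kind forms the bond between C6 and C7 and leaves the C11=C13 methylene in place. The allyl partner is taken as a butenolide and not as an open-chain (Z)-2-(bromomethyl)enoate. In the open-chain reagent C8 would be cis to the metal-bearing carbon, and a chair transition state would then lead to the 6,7-syn (cis-lactone) series. In 18 the ring holds C8 trans to the bromomethyl group, and the same chair gives the required 6,7-anti relationship. The aldehyde then enters anti to C9, which gives the C7/C8 relationship opposite to that of the target. This is corrected by starting from the (S)-aldehyde 12 and inverting C8 when the oxirane is closed.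

**Building blocks.** Bromobutenolide 18 comes from aldehyde 12 and methyl acrylate 13 through adduct 14, lactone 16 and silyl ether 17. Iodoenal 11 comes from but-2-yne-1,4-diol 7 through 8 and 10; the directed hydrometalation fixes iodine cis to the future C6, which is the Z geometry of C4=C5.

## Alternatives that were turned down

**Alternative 1:** The cut is at C7–C11 together with C11=C13. In the forward direction the anion of a phosphonoacetate ester on O6 opens a C7–C8 epoxide at C7 (5-exo, inversion). The resulting α-phosphono lactone is olefinated in the same flask with formaldehyde A2 to give the trans α-methylene lactone with a free C8 hydroxyl, A1.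
- For it: both bond-forming events are textbook reactions (carbanion opening of an epoxide, Horner–Wadsworth–Emmons methylenation with formaldehyde A2). C7 is set by SN2 inversion from a defined epoxide, so the C6–C8 triad is more predictable than anything in the chosen key step.
- Against it: it solves the easier half of the molecule. A1 is still acyclic at C1/C2 and lacks the O–C3 bond. The ten-membered ring, the furanone and the quaternary C10 would all have to be made afterwards, in the presence of the α-methylene lactone and through a ring that contains an alkyne. Six-endo opening at C8 and elimination of the allylic C6 ester are further risks.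
- Comparison: this alternative is stronger on the reliability and stereocontrol of its own key step. The chosen strategy offers in its place a key step that closes the ring and creates C10 at once, with the lactone kept masked until no nucleophile is left.

**Alternative 2:** No skeletal bond of the target is cut. A temporary C3–C8 bond is added to give a decalin, whose epoxy ketone sulfonylhydrazone fragments (Eschenmoser–Tanabe) with loss of nitrogen and sulfinate to the ten-membered enynone A3.
- For it: the medium ring appears by ring opening of a six–six bicycle, which avoids macrocyclisation and is a known, entropically easy process. Stereocentres can be set on a rigid decalin.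
- Against it: the decalin precursor, with its diol acetonide, lactone and tetrasubstituted epoxide, needs a long synthesis of its own. A3 holds an alkyne next to a Z-alkene in a ten-membered ring, which is strained. C8 emerges as a ketone that must be reduced stereoselectively while C7 beside it can epimerise. The C13 methylene, the C1 oxidation state and the furanone closure are all still missing.
- Comparison: this alternative is at least as strong on forming the ring by a known reaction type. The chosen strategy offers correct oxidation levels at C1 and C8 from the outset and far fewer adjustments after ring formation.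

**Alternative 3:** The cuts are at O–C3 and C10–C14. A ten-membered ring that holds a C10 ketone, a C1 tertiary carbinol bearing the methyl group and a C2≡C3 alkyne is treated with platinum dichloride A5. The ketone oxygen adds to C3 and the methyl group shifts from C1 to C10, giving the furanone-bridged core A4.
- For it: the furanone and the quaternary C10 form in one catalytic step. The C10 configuration is relayed stereospecifically from the C1 carbinol through a suprafacial 1,2-shift, which is better defined than the tether-controlled face selectivity of the chosen route. A4 already carries the lactone and is about three operations from the target.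
- Against it: it presupposes the strained cyclic ynone, whose ring closure is the unsolved problem. Methyl is a poor migrating group. The carbophilic platinum dichloride A5 can also engage the C4=C5 and C11=C13 alkenes (enyne cycloisomerisation), and the α-ketol can rearrange.
- Comparison: this alternative is stronger on the origin of the C10 configuration and on end-game length. The chosen strategy offers a ring closure that never places an alkyne in the ten-membered ring and that makes C10 in the ring-forming step itself.

Key step: step 18

## Route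

Step 1
Reactants: 1 3-hydroxybutan-2-one (acetoin, racemic)
Product: 3 2-methylfuran-3(2H)-one (racemic), via enaminone 2 (not isolated)
Conditions: Me2NCH(OMe)2 (1.5 equiv), 90 °C; then 1 M aq. HCl, THF, rt
Reagents that add atoms: N,N-dimethylformamide dimethyl acetal, COC(OC)N(C)C
Why: The amide acetal condenses with the methyl group of the ketone (the only α-position with two hydrogens) to give vinylogous amide 2; in aqueous acid the hydroxyl adds to the iminium carbon and dimethylamine is lost (enaminone formation, then cyclodehydration of an α'-hydroxy enaminone to a furan-3(2H)-one); 3 is volatile and enolisable and is used crude.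

Step 2
Reactants: 3 2-methylfuran-3(2H)-one
Product: 4 2-methyl-3-[tri(propan-2-yl)silyloxy]furan
Conditions: TIPSOTf, Et3N, CH2Cl2, 0 °C
Reagents that add atoms: triisopropylsilyl trifluoromethanesulfonate, CC(C)[Si](OS(=O)(=O)C(F)(F)F)(C(C)C)C(C)C
Why: Soft enolisation and O-silylation; aromatisation to the furan drives silylation onto oxygen, as known for 3(2H)-furanones, and the bulky silyl group makes the enol ether stable enough to purify on deactivated silica.

Step 3
Reactants: 4 2-methyl-3-[tri(propan-2-yl)silyloxy]furan
Product: 6 tributyl{5-methyl-4-[tri(propan-2-yl)silyloxy]furan-2-yl}stannane, via furyllithium 5 (not isolated)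
Conditions: n-BuLi, THF, −78 to 0 °C; then Bu3SnCl, −78 °C to rt
Reagents that add atoms: tributyltin chloride, CCCC[Sn](Cl)(CCCC)CCCC
Why: α-Lithiation of a furan: C5 is the only free α-position and is more acidic than the 2-methyl group or the C4 hydrogen; the furyllithium is trapped by the stannyl chloride (lithiation–stannylation).

Step 4
Reactants: 7 but-2-yne-1,4-diol
Product: 8 4-[(4-methoxyphenyl)methoxy]but-2-yn-1-ol
Conditions: NaH (1 equiv), PMBCl (1 equiv), Bu4NI (cat.), THF/DMF, 0 °C to rt; diol in threefold excess
Reagents that add atoms: 4-methoxybenzyl chloride, COc1ccc(CCl)cc1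
Why: Williamson monoetherification of a symmetrical diol; the excess of diol keeps bis-alkylation low and is removed by aqueous extraction.

Step 5
Reactants: 8 4-[(4-methoxyphenyl)methoxy]but-2-yn-1-ol
Product: 10 (2Z)-3-iodo-4-[(4-methoxyphenyl)methoxy]but-2-en-1-ol, via alkenylaluminate 9 (not isolated)
Conditions: NaAlH2(OCH2CH2OMe)2, THF, 0 °C; then I2, −78 °C
Reagents that add atoms: iodine, II
Why: Hydroxyl-directed trans-hydroalumination of the propargylic alcohol places aluminium on the distal alkyne carbon (the later C4) in the five-membered alkoxyaluminate 9; iodinolysis with retention gives the Z-iodoalkene in which iodine is cis to the CH2OH carbon (the later C6), the geometry needed at C4=C5.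

Step 6
Reactants: 10 (2Z)-3-iodo-4-[(4-methoxyphenyl)methoxy]but-2-en-1-ol
Product: 11 (2Z)-3-iodo-4-[(4-methoxyphenyl)methoxy]but-2-enal
Conditions: MnO2, CH2Cl2, rt
Reagents that add atoms: none
Why: Allylic alcohol oxidation under neutral conditions, which leaves the Z geometry and the benzyl-type ether untouched; the β-iodo enal is used without delay.

Step 7
Reactants: 12 (4S)-2,2-dimethyl-1,3-dioxolane-4-carbaldehyde ((S)-glyceraldehyde acetonide); 13 methyl prop-2-enoate
Product: 14 methyl 2-{[(4S)-2,2-dimethyl-1,3-dioxolan-4-yl](hydroxy)methyl}prop-2-enoate (both carbinol epimers)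
Conditions: DABCO (0.5 equiv), 1,4-dioxane/H2O 1:1, rt
Reagents that add atoms: none
Why: Morita–Baylis–Hillman reaction of a reactive α-alkoxy aldehyde; the weakly basic amine should not epimerise C8, and the new carbinol centre (C7) may form as a mixture because it becomes sp2 in step 10.

Step 8
Reactants: 14 methyl 2-{[(4S)-2,2-dimethyl-1,3-dioxolan-4-yl](hydroxy)methyl}prop-2-enoate
Product: 16 (5S)-4-hydroxy-5-(hydroxymethyl)-3-methylideneoxolan-2-one (C4 epimers), via triol ester 15 (not isolated)
Conditions: 1 M aq. HCl, THF, rt; then concentration from toluene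
Reagents that add atoms: none
Why: Acetal hydrolysis followed by acid-catalysed transesterification of the γ-hydroxyl (O8) onto the ester; the five-membered lactone is favoured over the six-membered one that the primary hydroxyl would give.

Step 9
Reactants: 16 (5S)-4-hydroxy-5-(hydroxymethyl)-3-methylideneoxolan-2-one
Product: 17 (5S)-5-{[tert-butyl(dimethyl)silyl]oxymethyl}-4-hydroxy-3-methylideneoxolan-2-one (C4 epimers)
Conditions: TBSCl (1.05 equiv), imidazole, CH2Cl2, −20 to 0 °C
Reagents that add atoms: tert-butyldimethylsilyl chloride, CC(C)(C)[Si](C)(C)Cl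
Why: The primary hydroxyl is silylated selectively over the ring-bound secondary allylic one (steric differentiation with a limiting amount of silyl chloride).

Step 10
Reactants: 17 (5S)-5-{[tert-butyl(dimethyl)silyl]oxymethyl}-4-hydroxy-3-methylideneoxolan-2-one
Product: 18 (5R)-3-(bromomethyl)-5-{[tert-butyl(dimethyl)silyl]oxymethyl}furan-2(5H)-one
Conditions: NBS, Me2S, CH2Cl2, −20 to 0 °C
Reagents that add atoms: N-bromosuccinimide, O=C1CCC(=O)N1Br
Why: Corey–Kim-type activation of the allylic alcohol as an alkoxysulfonium salt; bromide displaces it with allylic transposition to the conjugated endocyclic butenolide, so both carbinol epimers converge, and C8 is not involved.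

Step 11
Reactants: 18 (5R)-3-(bromomethyl)-5-{[tert-butyl(dimethyl)silyl]oxymethyl}furan-2(5H)-one; 11 (2Z)-3-iodo-4-[(4-methoxyphenyl)methoxy]but-2-enal
Product: 20 (4S,5R)-5-{[tert-butyl(dimethyl)silyl]oxymethyl}-4-{(1S,2Z)-1-hydroxy-3-iodo-4-[(4-methoxyphenyl)methoxy]but-2-en-1-yl}-3-methylideneoxolan-2-one (6S,7S,8R in target numbering), via allylzinc bromide 19 (not isolated)
Conditions: Zn dust, THF/sat. aq. NH4Cl 2:1, 0 °C to rt
Reagents that add atoms: none
Why: Barbier allylation through a closed six-membered chair (Zimmerman–Traxler) transition state with bond formation at the γ-carbon C7, which restores the exocyclic C11=C13 bond; the butenolide ring holds C8 trans to the CH2Zn group, so the chair should give the 6,7-anti relationship (that of the later trans 6,12-lactone), and the aldehyde approaches the ring face opposite to the silyloxymethyl group, which sets C7 relative to C8. The vinyl iodide and the ethers are inert to zinc under these conditions.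

Step 12
Reactants: 20 Barbier adduct (free C6 hydroxyl)
Product: 21 (4R,5R)-5-{[tert-butyl(dimethyl)silyl]oxymethyl}-4-{(1S,2Z)-1-{[tert-butyl(dimethyl)silyl]oxy}-3-iodo-4-[(4-methoxyphenyl)methoxy]but-2-en-1-yl}-3-methylideneoxolan-2-one
Conditions: TBSOTf, 2,6-lutidine, CH2Cl2, −78 °C
Reagents that add atoms: tert-butyldimethylsilyl trifluoromethanesulfonate, CC(C)(C)[Si](C)(C)OS(=O)(=O)C(F)(F)F
Why: Silylation of the only free, hindered secondary allylic hydroxyl with the silyl triflate at low temperature, where the lactone does not migrate.

Step 13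
Reactants: 21 C6-silylated lactone
Product: 22 (2R,3R,4S,5Z)-1,4-bis{[tert-butyl(dimethyl)silyl]oxy}-3-(3-hydroxyprop-1-en-2-yl)-6-iodo-7-[(4-methoxyphenyl)methoxy]hept-5-en-2-ol (6S,7R,8R in target numbering)
Conditions: iBu2AlH (4 equiv), CH2Cl2, −78 to 0 °C; aq. potassium sodium tartrate
Reagents that add atoms: none
Why: 1,2-Reduction of the α-methylene lactone through the lactol to the 2-methylene-1,4-diol; iBu2AlH does not add in a conjugate sense and leaves the vinyl iodide and the silyl ethers intact.

Step 14
Reactants: 22 C8,C12-diol
Product: 23 (2R,3R,4S,5Z)-1,4-bis{[tert-butyl(dimethyl)silyl]oxy}-3-{3-[tert-butyl(diphenyl)silyl]oxyprop-1-en-2-yl}-6-iodo-7-[(4-methoxyphenyl)methoxy]hept-5-en-2-ol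
Conditions: TBDPSCl (1.05 equiv), imidazole, CH2Cl2, 0 °C
Reagents that add atoms: tert-butyldiphenylsilyl chloride, CC(C)(C)[Si](Cl)(c1ccccc1)c1ccccc1
Why: The bulky silyl chloride reacts only with the primary allylic hydroxyl (C12) and leaves the secondary C8 hydroxyl free; this group is chosen because it survives step 16 and its hindered oxygen cannot compete as a nucleophile in steps 16 and 18.

Step 15
Reactants: 23 C8 alcohol
Product: 24 (2R,3S,4S,5Z)-1,4-bis{[tert-butyl(dimethyl)silyl]oxy}-3-{3-[tert-butyl(diphenyl)silyl]oxyprop-1-en-2-yl}-6-iodo-7-[(4-methoxyphenyl)methoxy]hept-5-en-2-yl methanesulfonate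
Conditions: MsCl, Et3N, CH2Cl2, 0 °C
Reagents that add atoms: methanesulfonyl chloride, CS(=O)(=O)Cl
Why: Sulfonylation of the only free hydroxyl through the sulfene; the configuration at C8 is unchanged.

Step 16
Reactants: 24 C8 mesylate
Product: 26 (2S)-2-[(1R,2S,3Z)-2-{[tert-butyl(dimethyl)silyl]oxy}-1-{3-[tert-butyl(diphenyl)silyl]oxyprop-1-en-2-yl}-4-iodo-5-[(4-methoxyphenyl)methoxy]pent-3-en-1-yl]oxirane (6S,7R,8S in target numbering), via hydroxy mesylate 25 (not isolated)
Conditions: CSA (0.1 equiv), MeOH/CH2Cl2 1:1, 0 °C; then K2CO3 (4 equiv), rt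
Reagents that add atoms: none
Why: Acid-catalysed methanolysis removes the unhindered primary silyl ether at C9 much faster than the hindered secondary one at C6 or the diphenyl-tert-butylsilyl ether; the C9 alkoxide then displaces the neighbouring mesylate (intramolecular Williamson reaction, 3-exo-tet, SN2) with inversion at C8, which turns the epimeric C8 of the Barbier adduct into the configuration of the target. O12 is blocked, so the competing five-membered ether cannot form.

Step 17
Reactants: 26 epoxy vinyl iodide; 6 tributyl{5-methyl-4-[tri(propan-2-yl)silyloxy]furan-2-yl}stannane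
Product: 27 (2S)-2-[(1R,2R,3Z)-2-{[tert-butyl(dimethyl)silyl]oxy}-1-{3-[tert-butyl(diphenyl)silyl]oxyprop-1-en-2-yl}-4-[(4-methoxyphenyl)methoxymethyl]-4-{5-methyl-4-[tri(propan-2-yl)silyloxy]furan-2-yl}but-3-en-1-yl]oxirane (6R,7R,8S in target numbering)
Conditions: Pd2(dba)3 (5 mol %), AsPh3 (20 mol %), CuI (10 mol %), DMF, rt, dark
Reagents that add atoms: none
Why: Stille coupling (oxidative addition of zerovalent palladium into the vinyl iodide, transmetalation of the 2-furyl stannane helped by AsPh3 and CuI, reductive elimination) with retention of the Z geometry; the neutral, fluoride-free conditions tolerate the oxirane and the silyl enol ether.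

Step 18
Reactants: 27 silyloxyfuran epoxide
Product: 28 (4Z,6R,7R,8R,10S)-6-{[tert-butyl(dimethyl)silyl]oxy}-12-{[tert-butyl(diphenyl)silyl]oxy}-8-hydroxy-15-[(4-methoxyphenyl)methoxy]-3,10-epoxygermacra-2,4,11(13)-trien-1-one
Conditions: BF3·OEt2 (1.5 equiv), 2,6-di-tert-butyl-4-methylpyridine (0.3 equiv), CH2Cl2 (0.002 M), −78 to −30 °C; sat. aq. NaHCO3
Reagents that add atoms: none
Why: Proposed new method: BF3 coordinates the oxirane oxygen and the 2-methyl-3-silyloxyfuran attacks the terminal oxirane carbon C9 with its 2-position C10, anti to the breaking C9–O bond (SN2), which forms the C9–C10 bond and a silyloxocarbenium ion at C1; loss of the silyl group to fluoride leaves the furan-3(2H)-one, and work-up frees the C8 hydroxyl. The closest known reaction types are the C2-selective Mukaiyama aldol and Michael additions of 2-substituted 3-silyloxyfurans, which also create a quaternary C2, and the BF3-mediated opening of epoxides by silyl enol ethers; a ring-closing version that joins the two has not been shown. The ten-membered carbocycle (nine-membered when counted through the furan oxygen) closes in an endo mode with respect to the oxirane, both oxirane carbons becoming ring members. C10 is the only new stereocentre and is controlled by the C6–C8 tether: the Z-C4=C5 bond holds C6 beside the furan, so the chain must arch over one π-face to reach C10, and the arch leading to the (10S) isomer should let the C6 silyloxy group, the C7 side arm and the C8–O bond point outward, whereas the other turns the C7 arm across the furan. C8 is not touched and keeps the configuration set in step 16. The step needs C9-over-C8 regioselectivity, secured by primary versus secondary substitution and by the still smaller ring that attack at C8 would give, and C10-over-C2 site selectivity on the furan, secured because only attack at C10 leads to a conjugated vinylogous ester. Competing opening by the ether oxygens is held back by the bulk of the silyl groups on O6 and O12, intermolecular reaction by high dilution, and protodesilylation by the hindered pyridine base. The nucleophile is neutral and non-basic, so no other position is enolised or epimerised.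

Step 19
Reactants: 28 macrocyclic C8 alcohol
Product: 29 (4Z,6R,7R,8R,10S)-6-{[tert-butyl(dimethyl)silyl]oxy}-12-{[tert-butyl(diphenyl)silyl]oxy}-15-[(4-methoxyphenyl)methoxy]-1-oxo-3,10-epoxygermacra-2,4,11(13)-trien-8-yl 2-methylprop-2-enoate
Conditions: methacrylic anhydride, Et3N, DMAP (cat.), CH2Cl2, 0 °C to rt
Reagents that add atoms: methacrylic anhydride, C=C(C)C(=O)OC(=O)C(C)=C
Why: DMAP-catalysed acylation of the secondary alcohol; C10 is now quaternary, so the furanone has no enolisable position and tolerates the amine base.

Step 20
Reactants: 29 bis-silyl ether methacrylate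
Product: 30 (4Z,6R,7S,8R,10S)-6,12-dihydroxy-15-[(4-methoxyphenyl)methoxy]-1-oxo-3,10-epoxygermacra-2,4,11(13)-trien-8-yl 2-methylprop-2-enoate
Conditions: HF·pyridine, pyridine, THF, 0 °C to rt
Reagents that add atoms: none
Why: Fluoride cleavage of both silyl ethers under mildly acidic conditions, which disfavour 1,3-acyl migration from O8 to O6 and conjugate addition to the methacrylate; the benzyl-type ether is stable.

Step 21
Reactants: 30 C6,C12-diol
Product: 33 (4Z,6R,7R,8R,10S)-15-[(4-methoxyphenyl)methoxy]-1-oxo-3,10-epoxygermacra-2,4,11(13)-trien-12,6-olid-8-yl 2-methylprop-2-enoate, via hydroxy enal 31 (not isolated), via lactol 32 (not isolated)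
Conditions: TEMPO (0.2 equiv), PhI(OAc)2 (3 equiv), CH2Cl2, rt
Reagents that add atoms: none
Why: Oxoammonium oxidation is selective for the primary allylic alcohol; aldehyde 31 is trapped by the C6 hydroxyl as lactol 32, which is oxidised on to the lactone (oxidative lactonisation of a 1,4-diol). O8 is acylated and O15 protected, so only the 6,12-lactone can form, and C6 keeps its configuration.

Step 22
Reactants: 33 p-methoxybenzyl ether of the target
Product: 34 (4Z,6R,7R,8R,10S)-15-hydroxy-1-oxo-3,10-epoxygermacra-2,4,11(13)-trien-12,6-olid-8-yl 2-methylprop-2-enoate (target)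
Conditions: DDQ (1.3 equiv), CH2Cl2/aq. NaH2PO4–Na2HPO4 buffer (pH 7) 10:1, 0 °C
Reagents that add atoms: none
Why: Oxidative cleavage of the p-methoxybenzyl ether by DDQ through the benzylic oxocarbenium ion, which the buffer hydrolyses; the electron-poor acrylate units and the vinylogous ester should not be oxidised at 0 °C, and the oxidant is kept near one equivalent to spare the freed allylic alcohol.

## Compound list

1 | 3-hydroxybutan-2-one (acetoin, racemic) | CC(O)C(C)=O | starting material
2 | (1E)-1-(dimethylamino)-4-hydroxypent-1-en-3-one | CC(O)C(=O)/C=C/N(C)C | intermediate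
3 | 2-methylfuran-3(2H)-one (racemic) | CC1OC=CC1=O | intermediate
4 | 2-methyl-3-[tri(propan-2-yl)silyloxy]furan | Cc1occc1O[Si](C(C)C)(C(C)C)C(C)C | intermediate
5 | {5-methyl-4-[tri(propan-2-yl)silyloxy]furan-2-yl}lithium | [Li]c1cc(O[Si](C(C)C)(C(C)C)C(C)C)c(C)o1 | intermediate
6 | tributyl{5-methyl-4-[tri(propan-2-yl)silyloxy]furan-2-yl}stannane | CCCC[Sn](CCCC)(CCCC)c1cc(O[Si](C(C)C)(C(C)C)C(C)C)c(C)o1 | intermediate
7 | but-2-yne-1,4-diol | OCC#CCO | starting material
8 | 4-[(4-methoxyphenyl)methoxy]but-2-yn-1-ol | OCC#CCOCc1ccc(OC)cc1 | intermediate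
9 | sodium cyclic alkenyl(alkoxy)bis(2-methoxyethoxy)aluminate (2,5-dihydro-1,2-oxaluminole, Al on the later C4) | [Na+].COCCO[Al-]1(OCCOC)OCC=C1COCc1ccc(OC)cc1 | intermediate
10 | (2Z)-3-iodo-4-[(4-methoxyphenyl)methoxy]but-2-en-1-ol | OC/C=C(\I)COCc1ccc(OC)cc1 | intermediate
11 | (2Z)-3-iodo-4-[(4-methoxyphenyl)methoxy]but-2-enal | O=C/C=C(\I)COCc1ccc(OC)cc1 | intermediate
12 | (4S)-2,2-dimethyl-1,3-dioxolane-4-carbaldehyde ((S)-glyceraldehyde acetonide) | O=C[C@@H]1COC(C)(C)O1 | starting material
13 | methyl prop-2-enoate (methyl acrylate) | C=CC(=O)OC | starting material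
14 | methyl 2-{[(4S)-2,2-dimethyl-1,3-dioxolan-4-yl](hydroxy)methyl}prop-2-enoate (both carbinol epimers) | C=C(C(O)[C@@H]1COC(C)(C)O1)C(=O)OC | intermediate
15 | methyl (4S)-3,4,5-trihydroxy-2-methylidenepentanoate (C3 epimers) | C=C(C(O)[C@@H](O)CO)C(=O)OC | intermediate
16 | (5S)-4-hydroxy-5-(hydroxymethyl)-3-methylideneoxolan-2-one (C4 epimers) | C=C1C(O)[C@H](CO)OC1=O | intermediate
17 | (5S)-5-{[tert-butyl(dimethyl)silyl]oxymethyl}-4-hydroxy-3-methylideneoxolan-2-one (C4 epimers) | C=C1C(O)[C@H](CO[Si](C)(C)C(C)(C)C)OC1=O | intermediate
18 | (5R)-3-(bromomethyl)-5-{[tert-butyl(dimethyl)silyl]oxymethyl}furan-2(5H)-one | BrCC1=C[C@H](CO[Si](C)(C)C(C)(C)C)OC1=O | intermediate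
19 | bromo{[(5R)-5-{[tert-butyl(dimethyl)silyl]oxymethyl}-2-oxo-2,5-dihydrofuran-3-yl]methyl}zinc | Br[Zn]CC1=C[C@H](CO[Si](C)(C)C(C)(C)C)OC1=O | intermediate
20 | (4S,5R)-5-{[tert-butyl(dimethyl)silyl]oxymethyl}-4-{(1S,2Z)-1-hydroxy-3-iodo-4-[(4-methoxyphenyl)methoxy]but-2-en-1-yl}-3-methylideneoxolan-2-one | C=C1C(=O)O[C@@H](CO[Si](C)(C)C(C)(C)C)[C@@H]1[C@H](O)/C=C(\I)COCc1ccc(OC)cc1 | intermediate
21 | (4R,5R)-5-{[tert-butyl(dimethyl)silyl]oxymethyl}-4-{(1S,2Z)-1-{[tert-butyl(dimethyl)silyl]oxy}-3-iodo-4-[(4-methoxyphenyl)methoxy]but-2-en-1-yl}-3-methylideneoxolan-2-one | C=C1C(=O)O[C@@H](CO[Si](C)(C)C(C)(C)C)[C@@H]1[C@H](O[Si](C)(C)C(C)(C)C)/C=C(\I)COCc1ccc(OC)cc1 | intermediate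
22 | (2R,3R,4S,5Z)-1,4-bis{[tert-butyl(dimethyl)silyl]oxy}-3-(3-hydroxyprop-1-en-2-yl)-6-iodo-7-[(4-methoxyphenyl)methoxy]hept-5-en-2-ol | C=C(CO)[C@H]([C@@H](O)CO[Si](C)(C)C(C)(C)C)[C@H](O[Si](C)(C)C(C)(C)C)/C=C(\I)COCc1ccc(OC)cc1 | intermediate
23 | (2R,3R,4S,5Z)-1,4-bis{[tert-butyl(dimethyl)silyl]oxy}-3-{3-[tert-butyl(diphenyl)silyl]oxyprop-1-en-2-yl}-6-iodo-7-[(4-methoxyphenyl)methoxy]hept-5-en-2-ol | C=C(CO[Si](c1ccccc1)(c1ccccc1)C(C)(C)C)[C@H]([C@@H](O)CO[Si](C)(C)C(C)(C)C)[C@H](O[Si](C)(C)C(C)(C)C)/C=C(\I)COCc1ccc(OC)cc1 | intermediate
24 | (2R,3S,4S,5Z)-1,4-bis{[tert-butyl(dimethyl)silyl]oxy}-3-{3-[tert-butyl(diphenyl)silyl]oxyprop-1-en-2-yl}-6-iodo-7-[(4-methoxyphenyl)methoxy]hept-5-en-2-yl methanesulfonate | C=C(CO[Si](c1ccccc1)(c1ccccc1)C(C)(C)C)[C@H]([C@@H](OS(C)(=O)=O)CO[Si](C)(C)C(C)(C)C)[C@H](O[Si](C)(C)C(C)(C)C)/C=C(\I)COCc1ccc(OC)cc1 | intermediate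
25 | (2R,3S,4S,5Z)-4-{[tert-butyl(dimethyl)silyl]oxy}-3-{3-[tert-butyl(diphenyl)silyl]oxyprop-1-en-2-yl}-1-hydroxy-6-iodo-7-[(4-methoxyphenyl)methoxy]hept-5-en-2-yl methanesulfonate | C=C(CO[Si](c1ccccc1)(c1ccccc1)C(C)(C)C)[C@H]([C@@H](OS(C)(=O)=O)CO)[C@H](O[Si](C)(C)C(C)(C)C)/C=C(\I)COCc1ccc(OC)cc1 | intermediate
26 | (2S)-2-[(1R,2S,3Z)-2-{[tert-butyl(dimethyl)silyl]oxy}-1-{3-[tert-butyl(diphenyl)silyl]oxyprop-1-en-2-yl}-4-iodo-5-[(4-methoxyphenyl)methoxy]pent-3-en-1-yl]oxirane | C=C(CO[Si](c1ccccc1)(c1ccccc1)C(C)(C)C)[C@H]([C@H]1CO1)[C@H](O[Si](C)(C)C(C)(C)C)/C=C(\I)COCc1ccc(OC)cc1 | intermediate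
27 | (2S)-2-[(1R,2R,3Z)-2-{[tert-butyl(dimethyl)silyl]oxy}-1-{3-[tert-butyl(diphenyl)silyl]oxyprop-1-en-2-yl}-4-[(4-methoxyphenyl)methoxymethyl]-4-{5-methyl-4-[tri(propan-2-yl)silyloxy]furan-2-yl}but-3-en-1-yl]oxirane | Cc1oc(/C(COCc2ccc(OC)cc2)=C\[C@@H](O[Si](C)(C)C(C)(C)C)[C@@H]([C@H]2CO2)C(=C)CO[Si](c2ccccc2)(c2ccccc2)C(C)(C)C)cc1O[Si](C(C)C)(C(C)C)C(C)C | intermediate
28 | (4Z,6R,7R,8R,10S)-6-{[tert-butyl(dimethyl)silyl]oxy}-12-{[tert-butyl(diphenyl)silyl]oxy}-8-hydroxy-15-[(4-methoxyphenyl)methoxy]-3,10-epoxygermacra-2,4,11(13)-trien-1-one | O[C@@H]1C[C@]2(C)OC(=CC2=O)/C(COCc2ccc(OC)cc2)=C\[C@@H](O[Si](C)(C)C(C)(C)C)[C@@H]1C(=C)CO[Si](c1ccccc1)(c1ccccc1)C(C)(C)C | intermediate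
29 | (4Z,6R,7R,8R,10S)-6-{[tert-butyl(dimethyl)silyl]oxy}-12-{[tert-butyl(diphenyl)silyl]oxy}-15-[(4-methoxyphenyl)methoxy]-1-oxo-3,10-epoxygermacra-2,4,11(13)-trien-8-yl 2-methylprop-2-enoate | C=C(C)C(=O)O[C@@H]1C[C@]2(C)OC(=CC2=O)/C(COCc2ccc(OC)cc2)=C\[C@@H](O[Si](C)(C)C(C)(C)C)[C@@H]1C(=C)CO[Si](c1ccccc1)(c1ccccc1)C(C)(C)C | intermediate
30 | (4Z,6R,7S,8R,10S)-6,12-dihydroxy-15-[(4-methoxyphenyl)methoxy]-1-oxo-3,10-epoxygermacra-2,4,11(13)-trien-8-yl 2-methylprop-2-enoate | C=C(C)C(=O)O[C@@H]1C[C@]2(C)OC(=CC2=O)/C(COCc2ccc(OC)cc2)=C\[C@@H](O)[C@@H]1C(=C)CO | intermediate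
31 | (4Z,6R,7S,8R,10S)-6-hydroxy-15-[(4-methoxyphenyl)methoxy]-1,12-dioxo-3,10-epoxygermacra-2,4,11(13)-trien-8-yl 2-methylprop-2-enoate | C=C(C)C(=O)O[C@@H]1C[C@]2(C)OC(=CC2=O)/C(COCc2ccc(OC)cc2)=C\[C@@H](O)[C@@H]1C(=C)C=O | intermediate
32 | (4Z,6R,7R,8R,10S)-12-hydroxy-15-[(4-methoxyphenyl)methoxy]-1-oxo-3,10:6,12-diepoxygermacra-2,4,11(13)-trien-8-yl 2-methylprop-2-enoate (lactol, both C12 epimers) | C=C(C)C(=O)O[C@@H]1C[C@]2(C)OC(=CC2=O)/C(COCc2ccc(OC)cc2)=C\[C@H]2OC(O)C(=C)[C@@H]21 | intermediate
33 | (4Z,6R,7R,8R,10S)-15-[(4-methoxyphenyl)methoxy]-1-oxo-3,10-epoxygermacra-2,4,11(13)-trien-12,6-olid-8-yl 2-methylprop-2-enoate | C=C(C)C(=O)O[C@@H]1C[C@]2(C)OC(=CC2=O)/C(COCc2ccc(OC)cc2)=C\[C@H]2OC(=O)C(=C)[C@@H]21 | intermediate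
34 | (4Z,6R,7R,8R,10S)-15-hydroxy-1-oxo-3,10-epoxygermacra-2,4,11(13)-trien-12,6-olid-8-yl 2-methylprop-2-enoate | C=C(C)C(=O)O[C@@H]1C[C@]2(C)OC(=CC2=O)/C(CO)=C\[C@H]2OC(=O)C(=C)[C@@H]21 | target

## Step count and least certain steps

Total step count: 22. Longest linear sequence: 16 steps (12 to 34, steps 7–22). The furan branch (steps 1–3) and the iodoenal branch (steps 4–6) are each three steps.

**Step 18 (key step, proposed new method).**
- What may go wrong: the oxirane may be opened by another nucleophile or rearrange by hydride shift before the strained ring closes. The Lewis acid may ionise the allylic C6 silyl ether, which is conjugated to the electron-rich furan. Adventitious acid may protodesilylate the furan. Attack may occur on the other face of C10, or between molecules.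
- Fallback (known chemistry, anionic instead of Lewis-acidic): it sets out from epoxide 26. MgI2·OEt2 in ether at low temperature opens the oxirane at its primary carbon to give the C9-iodo C8-hydroxy compound (iodohydrin) F1, and TESOTf with 2,6-lutidine converts it into the C8 triethylsilyl ether F2. Stille coupling of F2 with stannane 6 under the conditions of step 17 (the primary alkyl iodide is inert to this catalyst at room temperature) gives the silyloxyfuran primary iodide F3. CsF in DMF at high dilution cleaves the enol silyl ether selectively and the cesium 3-oxidofuran C-alkylates at C10 with the primary iodide, a fluoride-promoted enolate alkylation that closes the ring to the C8 triethylsilyl ether of the macrocycle F4. Pyridinium p-toluenesulfonate in methanol at 0 °C removes the triethylsilyl group and the route is rejoined at 28.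

**Step 11.**
- What may go wrong: loss of diastereoselectivity if part of the reaction runs through an open or boat transition state. The lactone may migrate from O8 to O6 under the reaction conditions, which would leave the wrong hydroxyl free for step 12. The β-iodo enal may isomerise from Z to E or be reduced on the zinc surface.
- Fallback: it sets out from hydroxy lactone 17. Acetic anhydride and pyridine give the allylic acetate F5. Copper-catalysed SN2' borylation (CuCl, KOtBu, B2pin2) gives the ring-locked 2-carbonyl allylboronate F6. Heating F6 with aldehyde 11 in toluene brings about a thermal allylboration through a tight boron-centred chair, and oxidative or aqueous work-up rejoins the route at 20.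

**Step 1.**
- What may go wrong: self-condensation or air oxidation of acetoin through its enediol, reaction of the free hydroxyl with the amide acetal, and oligomerisation or loss of the volatile furanone on isolation.
- Fallback: it sets out from 1. TBSCl and imidazole give 3-{[tert-butyl(dimethyl)silyl]oxy}butan-2-one F7. Claisen formylation with NaH and ethyl formate gives the hydroxymethylene ketone (1Z)-1-hydroxy-4-{[tert-butyl(dimethyl)silyl]oxy}pent-1-en-3-one F8. Aqueous HCl in THF removes the silyl group and brings about cyclodehydration, rejoining the route at 3.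

**Step 17.**
- What may go wrong: protodestannylation of the electron-rich furyl stannane, homocoupling, or slow transmetalation that leaves the vinyl iodide to decompose.
- Fallback: it sets out from furyllithium 5, generated as in step 3. ZnCl2 in THF gives the furylzinc chloride chloro{5-methyl-4-[tri(propan-2-yl)silyloxy]furan-2-yl}zinc F9. Negishi coupling of F9 with vinyl iodide 26 and Pd(PPh3)4 at 0 °C to room temperature rejoins the route at 27.

**Step 22.**
- What may go wrong: over-oxidation of the freed, doubly activated allylic alcohol to the enal, or oxidative damage to the dienyl furanone.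
- Fallback: it sets out from 33 and replaces oxidation by Lewis-acid-assisted nucleophilic debenzylation with MgBr2·OEt2 and Me2S in CH2Cl2, arriving directly at 34; no new compound is formed on the way, hence the entry F0.

## Further compounds

F1 | step 18 | iodohydrin from 26: C9 iodide, free C8 hydroxyl (6S,7R,8S in target numbering) | C=C(CO[Si](c1ccccc1)(c1ccccc1)C(C)(C)C)[C@H]([C@H](O)CI)[C@H](O[Si](C)(C)C(C)(C)C)/C=C(\I)COCc1ccc(OC)cc1
F2 | step 18 | C8 triethylsilyl ether of F1 | C=C(CO[Si](c1ccccc1)(c1ccccc1)C(C)(C)C)[C@H]([C@H](O[Si](CC)(CC)CC)CI)[C@H](O[Si](C)(C)C(C)(C)C)/C=C(\I)COCc1ccc(OC)cc1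
F3 | step 18 | silyloxyfuran with C9 primary iodide and C8 triethylsilyl ether | Cc1oc(/C(COCc2ccc(OC)cc2)=C\[C@@H](O[Si](C)(C)C(C)(C)C)[C@@H]([C@H](O[Si](CC)(CC)CC)CI)C(=C)CO[Si](c2ccccc2)(c2ccccc2)C(C)(C)C)cc1O[Si](C(C)C)(C(C)C)C(C)C
F4 | step 18 | C8 triethylsilyl ether of macrocycle 28 | CC[Si](CC)(CC)O[C@@H]1C[C@]2(C)OC(=CC2=O)/C(COCc2ccc(OC)cc2)=C\[C@@H](O[Si](C)(C)C(C)(C)C)[C@@H]1C(=C)CO[Si](c1ccccc1)(c1ccccc1)C(C)(C)C
F5 | step 11 | (2S)-2-{[tert-butyl(dimethyl)silyl]oxymethyl}-4-methylidene-5-oxooxolan-3-yl acetate (C3 epimers) | C=C1C(OC(C)=O)[C@H](CO[Si](C)(C)C(C)(C)C)OC1=O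
F6 | step 11 | (5R)-5-{[tert-butyl(dimethyl)silyl]oxymethyl}-3-[(4,4,5,5-tetramethyl-1,3,2-dioxaborolan-2-yl)methyl]furan-2(5H)-one | CC1(C)OB(CC2=C[C@H](CO[Si](C)(C)C(C)(C)C)OC2=O)OC1(C)C
F7 | step 1 | 3-{[tert-butyl(dimethyl)silyl]oxy}butan-2-one | CC(O[Si](C)(C)C(C)(C)C)C(C)=O
F8 | step 1 | (1Z)-1-hydroxy-4-{[tert-butyl(dimethyl)silyl]oxy}pent-1-en-3-one | CC(O[Si](C)(C)C(C)(C)C)C(=O)/C=C\O
F9 | step 17 | chloro{5-methyl-4-[tri(propan-2-yl)silyloxy]furan-2-yl}zinc | Cl[Zn]c1cc(O[Si](C(C)C)(C(C)C)C(C)C)c(C)o1
F0 | step 22 | none | none
A1 | alternative 1 | trans α-methylene-γ-butyrolactone with free C8 hydroxyl, C1/C10 diol acetonide, C15 silyl ether and silylated C2≡C3 alkyne | CC1(C)OC[C@](C)(C[C@@H](O)[C@H]2C(=C)C(=O)O[C@@H]2/C=C(CO[Si](C)(C)C(C)(C)C)\C#C[Si](C(C)C)(C(C)C)C(C)C)O1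
A2 | alternative 1 | formaldehyde | C=O
A3 | alternative 2 | ten-membered enynone with C8 ketone, C2≡C3 alkyne, C1/C10 diol acetonide and 6,12-lactone lacking the C13 methylene | C1[C@]2(C)OC(C)(C)O[C@@H]2C#C/C(CO[Si](C)(C)C(C)(C)C)=C\[C@H]2OC(=O)C[C@@H]2C1=O
A4 | alternative 3 | furanone-bridged lactone core with C8 triethylsilyl and C15 tert-butyldimethylsilyl ethers | CC[Si](CC)(CC)O[C@@H]1C[C@]2(C)OC(=CC2=O)/C(CO[Si](C)(C)C(C)(C)C)=C\[C@H]2OC(=O)C(=C)[C@@H]21
A5 | alternative 3 | platinum dichloride | Cl[Pt]Cl
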